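The dihydrofuran ring (O1, C2, C3, C3a, C7a) is read as the adduct of an aldehyde C2=O1 with an ortho-iodo arylacetyl unit: C3 is an enolisable arylacetic α-carbon and C7a, two atoms away across C3a, carries iodine, so the pair acts as a 1,3-donor/acceptor. In one flask an Evans boron syn-aldol forges C2–C3 and sets both ring stereocentres, and CuI-catalysed Ullmann etherification then joins O1 to C7a; the precursor is an acyclic N-arylacetyl oxazolidinone without the furan ring. The freed C3 acid next directs C4–H olefination with an acrylate of an (R)-lactate made from methyl (R)-glycidate, and debenzylation completes the route.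

Key step: step 4

Remark: ring atoms are numbered as in 2,3-dihydro-1-benzofuran (O1, C2, C3, C3a, C4 to C7, C7a); compounds 1, 5, 8, 15 and 16 are taken as catalogue compounds.

Step 1
Reactants: 1 3-hydroxy-2-iodobenzaldehyde
Product: 2 3-(benzyloxy)-2-iodobenzaldehyde
Conditions: BnBr, K2CO3, DMF, 25 °C
Reagents that add atoms: benzyl bromide, BrCc1ccccc1
Why: Williamson etherification of the phenoxide with benzyl bromide is routine and creates no stereocentre.

Step 2
Reactants: 2 3-(benzyloxy)-2-iodobenzaldehyde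
Product: 4 2-[3-(benzyloxy)-2-iodophenyl]acetic acid, via trichloromethyl carbinol 3 (not isolated)
Conditions: CCl3CO2Na, CCl3CO2H, DMF, 25 °C; then NaBH4, NaOH, t-BuOH, 55 °C; aq. HCl
Reagents that add atoms: sodium trichloroacetate, [Na+].[O-]C(=O)C(Cl)(Cl)Cl; sodium hydroxide, [Na+].[OH-]
Why: Jocic–Reeve reductive homologation, in which trichloromethyl anion from decarboxylating trichloroacetate adds to the aldehyde, hydroxide closes carbinol 3 to a gem-dichloroepoxide, hydride opens it at the benzylic carbon and the acyl chloride is hydrolysed, should give the one-carbon-extended acid with no stereocentre left.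

Step 3
Reactants: 4 2-[3-(benzyloxy)-2-iodophenyl]acetic acid; 5 (S)-4-benzyl-1,3-oxazolidin-2-one
Product: 7 (S)-4-benzyl-3-{2-[3-(benzyloxy)-2-iodophenyl]acetyl}-1,3-oxazolidin-2-one, via mixed pivalic anhydride 6 (not isolated)
Conditions: PivCl, Et3N, THF, −20 °C; then 5, LiCl, −20 → 25 °C
Reagents that add atoms: none
Why: N-acylation of the oxazolidinone through the mixed pivalic anhydride under LiCl/Et3N activation is the standard loading of an Evans auxiliary and does not touch its stereocentre.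

Step 4
Reactants: 7 (S)-4-benzyl-3-{2-[3-(benzyloxy)-2-iodophenyl]acetyl}-1,3-oxazolidin-2-one; 8 3,4-bis(benzyloxy)benzaldehyde
Product: 12 (S)-4-benzyl-3-{[(2S,3S)-7-(benzyloxy)-2-[3,4-bis(benzyloxy)phenyl]-2,3-dihydro-1-benzofuran-3-yl]carbonyl}-1,3-oxazolidin-2-one, via boron enolate 9 (not isolated), via boron aldolate 10 (not isolated), via syn-aldol adduct 11 (not isolated)
Conditions: Bu2BOTf, iPr2NEt, CH2Cl2, 0 °C; 8, −78 → 0 °C; MeOH, evaporate; then CuI (10 mol %), 3,4,7,8-tetramethyl-1,10-phenanthroline (20 mol %), K3PO4, MeCN, 25–40 °C, same flask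
Reagents that add atoms: none
Why: Soft enolisation (Bu2BOTf, iPr2NEt) gives the Z boron enolate 9, which adds to aldehyde 8 through a closed Zimmerman–Traxler chair to form C2–C3 (Evans syn-aldol); methanolysis of borinate 10 frees the C2 hydroxyl of 11, whose alkoxide on monovalent copper undergoes oxidative addition of the neighbouring C7a–I bond and C–O reductive elimination from trivalent copper to form O1–C7a (Ullmann-type etherification). The closest known reaction types are the boron aldol of N-arylacetyl oxazolidinones and the copper-catalysed intramolecular O-arylation of 1-aryl-2-(2-haloaryl)ethanols to 2-aryl-2,3-dihydrobenzofurans, run here back to back without isolating 11. The one ring that closes is the dihydrofuran, in a 5-exo sense at the arene (O1 attacks C7a, the C7a–I bond lying outside the new ring), through a six-membered O1–Cu–C7a metallacycle. C3 (S) and C2 (S) are both set in the aldol: the benzyl group of the (S)-oxazolidinone shields one face of the Z enolate in the dipole-minimised chair and the chair places the C3 aryl group and the C2 oxygen syn, and since ring closure breaks no bond at either centre the syn adduct maps onto the trans-2,3 ring, which is also the thermodynamically preferred arrangement. The step needs O-arylation to outrun retro-aldol cleavage, acyl transfer of the alkoxide onto the oxazolidinone carbonyl and β-elimination; the intramolecular five-ring closure, the iodide, a ligand that permits 25–40 °C and the weak base K3PO4 are chosen to secure this. Site selectivity is not an issue because C7a carries the only carbon–halogen bond and the imide has no N–H or second hydroxyl to compete.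

Step 5
Reactants: 12 (S)-4-benzyl-3-{[(2S,3S)-7-(benzyloxy)-2-[3,4-bis(benzyloxy)phenyl]-2,3-dihydro-1-benzofuran-3-yl]carbonyl}-1,3-oxazolidin-2-one
Product: 14 (2S,3S)-7-(benzyloxy)-2-[3,4-bis(benzyloxy)phenyl]-2,3-dihydro-1-benzofuran-3-carboxylic acid, via peroxy acid 13 (not isolated)
Conditions: LiOH·H2O, 30% H2O2, THF/H2O, 0 °C; then aq. Na2SO3; HCl to pH 2
Reagents that add atoms: hydrogen peroxide, OO
Why: Hydroperoxide cleavage of the Evans imide should work because the α-effect nucleophile LiOOH attacks the exocyclic carbonyl selectively at 0 °C and is too weakly basic to enolise C3, so both ring stereocentres are kept and sulfite reduces peroxy acid 13 to the acid.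

Step 6
Reactants: 15 1,2-bis(benzyloxy)-4-bromobenzene; 16 methyl (R)-oxirane-2-carboxylate
Product: 18 methyl (R)-3-[3,4-bis(benzyloxy)phenyl]-2-hydroxypropanoate, via aryl Grignard reagent 17 (not isolated)
Conditions: Mg, THF, 45 °C; then CuI (10 mol %), 16, THF, −40 → −20 °C; aq. NH4Cl
Reagents that add atoms: none
Why: Copper-catalysed Grignard opening of the epoxide at its unsubstituted carbon (SN2) should outpace addition to the ester at low temperature and leaves the oxygen-bearing stereocentre of the chiral-pool glycidate untouched, so the (R) configuration is carried into 18.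

Step 7
Reactants: 18 methyl (R)-3-[3,4-bis(benzyloxy)phenyl]-2-hydroxypropanoate
Product: 19 methyl (R)-2-(acryloyloxy)-3-[3,4-bis(benzyloxy)phenyl]propanoate
Conditions: acryloyl chloride, Et3N, DMAP (cat.), CH2Cl2, 0 °C
Reagents that add atoms: acryloyl chloride, C=CC(=O)Cl
Why: DMAP-catalysed O-acylation of the secondary alcohol with the acid chloride proceeds with retention because no bond to the stereocentre is broken.

Step 8
Reactants: 14 (2S,3S)-7-(benzyloxy)-2-[3,4-bis(benzyloxy)phenyl]-2,3-dihydro-1-benzofuran-3-carboxylic acid; 19 methyl (R)-2-(acryloyloxy)-3-[3,4-bis(benzyloxy)phenyl]propanoate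
Product: 20 (2S,3S)-7-(benzyloxy)-2-[3,4-bis(benzyloxy)phenyl]-4-[(E)-3-{[(R)-3-[3,4-bis(benzyloxy)phenyl]-1-methoxy-1-oxopropan-2-yl]oxy}-3-oxoprop-1-en-1-yl]-2,3-dihydro-1-benzofuran-3-carboxylic acid
Conditions: Pd(OAc)2 (5 mol %), N-acetyl-L-isoleucine (10 mol %), KHCO3, O2 (1 atm), tert-amyl alcohol, 85 °C; aq. HCl work-up
Reagents that add atoms: none
Why: In this carboxylate-directed C–H olefination (Fujiwara–Moritani type) the potassium carboxylate on C3 steers divalent palladium into the only free ortho C–H bond (C4) through a six-membered palladacycle, acrylate insertion and β-hydride elimination give the E alkene, O2 reoxidises zerovalent palladium, and no stereocentre is formed or should be epimerised under bicarbonate.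

Step 9
Reactants: 20 (2S,3S)-7-(benzyloxy)-2-[3,4-bis(benzyloxy)phenyl]-4-[(E)-3-{[(R)-3-[3,4-bis(benzyloxy)phenyl]-1-methoxy-1-oxopropan-2-yl]oxy}-3-oxoprop-1-en-1-yl]-2,3-dihydro-1-benzofuran-3-carboxylic acid
Product: 21 (2S,3S)-2-(3,4-dihydroxyphenyl)-4-[(E)-3-{[(R)-3-(3,4-dihydroxyphenyl)-1-methoxy-1-oxopropan-2-yl]oxy}-3-oxoprop-1-en-1-yl]-7-hydroxy-2,3-dihydro-1-benzofuran-3-carboxylic acid
Conditions: BCl3, pentamethylbenzene, CH2Cl2, −78 °C; then MeOH
Reagents that add atoms: none
Why: In this Lewis-acid debenzylation BCl3 activates the aryl benzyl ethers at −78 °C and pentamethylbenzene traps the benzyl cations by Friedel–Crafts alkylation, so all five phenols should be freed without touching the methyl ester, the enoate, the carboxylic acid or the three stereocentres.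

Compound list
1 | 3-hydroxy-2-iodobenzaldehyde | O=Cc1cccc(O)c1I | starting material
2 | 3-(benzyloxy)-2-iodobenzaldehyde | O=Cc1cccc(OCc2ccccc2)c1I | intermediate
3 | 1-[3-(benzyloxy)-2-iodophenyl]-2,2,2-trichloroethan-1-ol (racemic) | OC(c1cccc(OCc2ccccc2)c1I)C(Cl)(Cl)Cl | intermediate
4 | 2-[3-(benzyloxy)-2-iodophenyl]acetic acid | OC(=O)Cc1cccc(OCc2ccccc2)c1I | intermediate
5 | (S)-4-benzyl-1,3-oxazolidin-2-one | O=C1N[C@@H](Cc2ccccc2)CO1 | starting material
6 | 2-[3-(benzyloxy)-2-iodophenyl]acetic pivalic anhydride | CC(C)(C)C(=O)OC(=O)Cc1cccc(OCc2ccccc2)c1I | intermediate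
7 | (S)-4-benzyl-3-{2-[3-(benzyloxy)-2-iodophenyl]acetyl}-1,3-oxazolidin-2-one | O=C(Cc1cccc(OCc2ccccc2)c1I)N1C(=O)OC[C@@H]1Cc1ccccc1 | intermediate
8 | 3,4-bis(benzyloxy)benzaldehyde | O=Cc1ccc(OCc2ccccc2)c(OCc2ccccc2)c1 | starting material
9 | (S)-4-benzyl-3-{(Z)-2-[3-(benzyloxy)-2-iodophenyl]-1-[(dibutylboranyl)oxy]ethenyl}-1,3-oxazolidin-2-one | CCCCB(CCCC)O/C(=C\c1cccc(OCc2ccccc2)c1I)N1C(=O)OC[C@@H]1Cc1ccccc1 | intermediate
10 | (S)-4-benzyl-3-{(2S,3S)-2-[3-(benzyloxy)-2-iodophenyl]-3-[3,4-bis(benzyloxy)phenyl]-3-[(dibutylboranyl)oxy]propanoyl}-1,3-oxazolidin-2-one | O=C([C@@H](c1cccc(OCc2ccccc2)c1I)[C@H](OB(CCCC)CCCC)c1ccc(OCc2ccccc2)c(OCc2ccccc2)c1)N1C(=O)OC[C@@H]1Cc1ccccc1 | intermediate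
11 | (S)-4-benzyl-3-{(2S,3S)-2-[3-(benzyloxy)-2-iodophenyl]-3-[3,4-bis(benzyloxy)phenyl]-3-hydroxypropanoyl}-1,3-oxazolidin-2-one | O=C([C@@H](c1cccc(OCc2ccccc2)c1I)[C@H](O)c1ccc(OCc2ccccc2)c(OCc2ccccc2)c1)N1C(=O)OC[C@@H]1Cc1ccccc1 | intermediate
12 | (S)-4-benzyl-3-{[(2S,3S)-7-(benzyloxy)-2-[3,4-bis(benzyloxy)phenyl]-2,3-dihydro-1-benzofuran-3-yl]carbonyl}-1,3-oxazolidin-2-one | O=C(N1C(=O)OC[C@@H]1Cc1ccccc1)[C@H]1c2cccc(OCc3ccccc3)c2O[C@@H]1c1ccc(OCc2ccccc2)c(OCc2ccccc2)c1 | intermediate
13 | (2S,3S)-7-(benzyloxy)-2-[3,4-bis(benzyloxy)phenyl]-2,3-dihydro-1-benzofuran-3-carboperoxoic acid | OOC(=O)[C@H]1c2cccc(OCc3ccccc3)c2O[C@@H]1c1ccc(OCc2ccccc2)c(OCc2ccccc2)c1 | intermediate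
14 | (2S,3S)-7-(benzyloxy)-2-[3,4-bis(benzyloxy)phenyl]-2,3-dihydro-1-benzofuran-3-carboxylic acid | OC(=O)[C@H]1c2cccc(OCc3ccccc3)c2O[C@@H]1c1ccc(OCc2ccccc2)c(OCc2ccccc2)c1 | intermediate
15 | 1,2-bis(benzyloxy)-4-bromobenzene | Brc1ccc(OCc2ccccc2)c(OCc2ccccc2)c1 | starting material
16 | methyl (R)-oxirane-2-carboxylate (methyl (R)-glycidate) | COC(=O)[C@H]1CO1 | starting material
17 | [3,4-bis(benzyloxy)phenyl]magnesium bromide | Br[Mg]c1ccc(OCc2ccccc2)c(OCc2ccccc2)c1 | intermediate
18 | methyl (R)-3-[3,4-bis(benzyloxy)phenyl]-2-hydroxypropanoate | COC(=O)[C@@H](Cc1ccc(OCc2ccccc2)c(OCc2ccccc2)c1)O | intermediate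
19 | methyl (R)-2-(acryloyloxy)-3-[3,4-bis(benzyloxy)phenyl]propanoate | COC(=O)[C@@H](Cc1ccc(OCc2ccccc2)c(OCc2ccccc2)c1)OC(=O)C=C | intermediate
20 | (2S,3S)-7-(benzyloxy)-2-[3,4-bis(benzyloxy)phenyl]-4-[(E)-3-{[(R)-3-[3,4-bis(benzyloxy)phenyl]-1-methoxy-1-oxopropan-2-yl]oxy}-3-oxoprop-1-en-1-yl]-2,3-dihydro-1-benzofuran-3-carboxylic acid | COC(=O)[C@@H](Cc1ccc(OCc2ccccc2)c(OCc2ccccc2)c1)OC(=O)/C=C/c1ccc(OCc2ccccc2)c2c1[C@H](C(=O)O)[C@@H](c1ccc(OCc3ccccc3)c(OCc3ccccc3)c1)O2 | intermediate
21 | (2S,3S)-2-(3,4-dihydroxyphenyl)-4-[(E)-3-{[(R)-3-(3,4-dihydroxyphenyl)-1-methoxy-1-oxopropan-2-yl]oxy}-3-oxoprop-1-en-1-yl]-7-hydroxy-2,3-dihydro-1-benzofuran-3-carboxylic acid (CNP0120702.1) | COC(=O)[C@@H](Cc1ccc(O)c(O)c1)OC(=O)/C=C/c1ccc(O)c2c1[C@H](C(=O)O)[C@@H](c1ccc(O)c(O)c1)O2 | target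

Total step count: 9. Longest linear sequence: 7 steps (steps 1, 2, 3, 4, 5, 8, 9).

Steps most likely to fail

Step 4. Once the boron is removed, retro-aldol cleavage, acyl transfer of the alkoxide onto the oxazolidinone or β-elimination may outpace the copper-mediated ring closure and erode yield and stereochemical purity. The fallback takes the carbonyl away before the ring is closed; it sets out from 7 and 8 and returns at 14. The same boron aldol is stopped by oxidative work-up (H2O2, pH 7 buffer, MeOH) and aldol 11 is isolated. LiBH4 (THF, 1 equiv MeOH, 0 °C) removes the auxiliary reductively to give the (1S,2R)-diol F1. TBSCl and imidazole (CH2Cl2, 0 °C) silylate the primary hydroxyl to give the mono-silyl ether F2. With no carbonyl left, ordinary Ullmann etherification (CuI, 1,10-phenanthroline, Cs2CO3, toluene, 110 °C) should close the ring to the cyclised silyl ether F3. TBAF (THF) frees the primary alcohol F4, and TEMPO/PhI(OAc)2 in MeCN/H2O oxidises it to acid 14.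

Step 9. Lewis-acid-triggered opening of the benzylic C2–O1 bond, incomplete cleavage of five benzyl ethers or ring benzylation by escaped benzyl cations may occur on the fully assembled molecule. The fallback exchanges benzyl for acetyl before the alkene is present, so that hydrogenolysis can be used on the dihydrobenzofuran; it sets out from 14 and 19 and returns at 21. Hydrogenolysis of 14 (H2, Pd/C, EtOAc/MeOH) gives the triphenol acid F5, and Ac2O in cold aqueous NaOH under argon acetylates the phenols only to give the triacetate acid F6. BCl3/pentamethylbenzene on 19, which has no sensitive ring, gives the catechol acrylate F7, and Ac2O/pyridine gives the diacetate acrylate F8. The olefination conditions of step 8 applied to F6 and F8 should give the pentaacetate F9, and N2H4·HOAc (DMF, 25 °C) removes the aryl acetates to give 21.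

Step 5. Base-induced β-elimination through the C3 enolate, which opens the O1–C2 bond, or attack at the endocyclic carbamate carbonyl may compete with exocyclic cleavage. The fallback avoids hydroxide altogether; it sets out from 12 and returns at 14. Yb(OTf)3-catalysed methanolysis (MeOH, CH2Cl2, 25 °C) should give the methyl ester F10, and Me3SnOH (1,2-dichloroethane, 80 °C) hydrolyses it under neutral conditions to 14.

Further compounds
F1 | step 4 | (1S,2R)-2-[3-(benzyloxy)-2-iodophenyl]-1-[3,4-bis(benzyloxy)phenyl]propane-1,3-diol | OC[C@@H](c1cccc(OCc2ccccc2)c1I)[C@H](O)c1ccc(OCc2ccccc2)c(OCc2ccccc2)c1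
F2 | step 4 | (1S,2R)-2-[3-(benzyloxy)-2-iodophenyl]-1-[3,4-bis(benzyloxy)phenyl]-3-[(tert-butyldimethylsilyl)oxy]propan-1-ol | CC(C)(C)[Si](C)(C)OC[C@@H](c1cccc(OCc2ccccc2)c1I)[C@H](O)c1ccc(OCc2ccccc2)c(OCc2ccccc2)c1
F3 | step 4 | {[(2S,3R)-7-(benzyloxy)-2-[3,4-bis(benzyloxy)phenyl]-2,3-dihydro-1-benzofuran-3-yl]methoxy}(tert-butyl)dimethylsilane | CC(C)(C)[Si](C)(C)OC[C@H]1c2cccc(OCc3ccccc3)c2O[C@@H]1c1ccc(OCc2ccccc2)c(OCc2ccccc2)c1
F4 | step 4 | [(2S,3R)-7-(benzyloxy)-2-[3,4-bis(benzyloxy)phenyl]-2,3-dihydro-1-benzofuran-3-yl]methanol | OC[C@H]1c2cccc(OCc3ccccc3)c2O[C@@H]1c1ccc(OCc2ccccc2)c(OCc2ccccc2)c1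
F5 | step 9 | (2S,3S)-2-(3,4-dihydroxyphenyl)-7-hydroxy-2,3-dihydro-1-benzofuran-3-carboxylic acid | OC(=O)[C@H]1c2cccc(O)c2O[C@@H]1c1ccc(O)c(O)c1
F6 | step 9 | (2S,3S)-7-acetoxy-2-(3,4-diacetoxyphenyl)-2,3-dihydro-1-benzofuran-3-carboxylic acid | OC(=O)[C@H]1c2cccc(OC(C)=O)c2O[C@@H]1c1ccc(OC(C)=O)c(OC(C)=O)c1
F7 | step 9 | methyl (R)-2-(acryloyloxy)-3-(3,4-dihydroxyphenyl)propanoate | COC(=O)[C@@H](Cc1ccc(O)c(O)c1)OC(=O)C=C
F8 | step 9 | methyl (R)-2-(acryloyloxy)-3-(3,4-diacetoxyphenyl)propanoate | COC(=O)[C@@H](Cc1ccc(OC(C)=O)c(OC(C)=O)c1)OC(=O)C=C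
F9 | step 9 | (2S,3S)-7-acetoxy-2-(3,4-diacetoxyphenyl)-4-[(E)-3-{[(R)-3-(3,4-diacetoxyphenyl)-1-methoxy-1-oxopropan-2-yl]oxy}-3-oxoprop-1-en-1-yl]-2,3-dihydro-1-benzofuran-3-carboxylic acid | COC(=O)[C@@H](Cc1ccc(OC(C)=O)c(OC(C)=O)c1)OC(=O)/C=C/c1ccc(OC(C)=O)c2c1[C@H](C(=O)O)[C@@H](c1ccc(OC(C)=O)c(OC(C)=O)c1)O2
F10 | step 5 | methyl (2S,3S)-7-(benzyloxy)-2-[3,4-bis(benzyloxy)phenyl]-2,3-dihydro-1-benzofuran-3-carboxylate | COC(=O)[C@H]1c2cccc(OCc3ccccc3)c2O[C@@H]1c1ccc(OCc2ccccc2)c(OCc2ccccc2)c1
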